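**Retrosynthetic overview** (chain numbered as tridecane: C1 = ArCH2, C2 = CH(OAc), C8 = ketone)
1. Last step: hydrogenolysis of two phenol benzyl ethers.
2. Key disconnection C5–C6: a primary C5 radical adds to the CH2 terminus (C6) of oct-1-en-3-one. The radical and the finished C2 acetate are released together by ring-opening β-scission of a cyclic peroxyketal, made in the same flask by ozonolysis of an (R)-alkenol.
3. Enabling feature: the acetate oxygen on C2 and C5 are 1,5-related, so the acetyl carbon can be tied to both in a six-membered 2-methyltetrahydropyran (O, acetyl C, C5, C4, C3, C2). Scission of its anomeric alkoxyl radical returns the acetate and leaves the radical at C5; the C8 ketone makes C6 the β-carbon of a vinyl ketone.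
4. The alkenol comes from two copper-catalysed Grignard openings on the C3 unit of (S)-epichlorohydrin (aryl first, then 3-methylbut-3-enyl); the C2 stereocentre is taken from the chiral pool.
5. Rings: the benzene ring is bought; the only ring formed is the temporary tetrahydropyran, closed and opened within step 4.

Key step: step 4

Assumptions: 1,3-bis(benzyloxy)-5-bromobenzene, (S)-epichlorohydrin, 4-bromo-2-methylbut-1-ene and oct-1-en-3-one are taken as commercial. Peroxyketal 10 should form as both epimers at its ring carbon C2, which does not matter because that carbon becomes the acetate carbonyl.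

**Step 1**
Reactants: 1 1,3-bis(benzyloxy)-5-bromobenzene; 2 (S)-epichlorohydrin
Product: 4 (2S)-1-[3,5-bis(benzyloxy)phenyl]-3-chloropropan-2-ol, via aryl Grignard reagent 3 (not isolated)
Conditions: Mg, THF, 40 °C; then CuI (10 mol%), 2, THF, −40 → 0 °C; aq. NH4Cl
Reagents that add atoms: none
Why: Copper-catalysed SN2 opening of the epoxide at its unsubstituted CH2 by the aryl Grignard reagent should outrun chloride displacement at low temperature; the stereocentre of 2 is not touched.

**Step 2**
Reactants: 4 (2S)-1-[3,5-bis(benzyloxy)phenyl]-3-chloropropan-2-ol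
Product: 5 (2S)-2-[3,5-bis(benzyloxy)benzyl]oxirane
Conditions: NaOH (powdered), Et2O, rt
Reagents that add atoms: none
Why: Intramolecular Williamson etherification (3-exo-tet) of the chlorohydrin alkoxide; the carbinol C–O bond is not broken, so the configuration is retained.

**Step 3**
Reactants: 5 (2S)-2-[3,5-bis(benzyloxy)benzyl]oxirane; 6 4-bromo-2-methylbut-1-ene
Product: 8 (2R)-1-[3,5-bis(benzyloxy)phenyl]-6-methylhept-6-en-2-ol, via alkenyl Grignard reagent 7 (not isolated)
Conditions: Mg, THF, rt; then CuI (10 mol%), 5, THF, −30 → 0 °C; aq. NH4Cl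
Reagents that add atoms: none
Why: Copper-catalysed opening of the terminal epoxide at CH2 by a primary alkyl Grignard reagent; the C–O bond at the stereocentre is untouched (the descriptor changes from S to R only through CIP priorities).

**Step 4**
Reactants: 8 (2R)-1-[3,5-bis(benzyloxy)phenyl]-6-methylhept-6-en-2-ol; 9 oct-1-en-3-one
Product: 11 (2R)-1-[3,5-bis(benzyloxy)phenyl]-8-oxotridecan-2-yl acetate, via cyclic peroxyketal 10 (not isolated)
Conditions: O3, CH2Cl2, −78 °C (Sudan Red 7B end point); Ar purge; then MeOH, 9 (5 equiv), FeSO4·7H2O (2.5 equiv), −78 °C → rt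
Reagents that add atoms: ozone, [O-][O+]=O
Why: Proposed new method: ozone should cleave the 1,1-disubstituted alkene of 8 to formaldehyde and the ketone O-oxide (the more substituted Criegee fragment), which the C2 hydroxyl captures by 6-exo-trig attack to close the temporary tetrahydropyran ring of 10; Fe(II) then reduces the O–O bond, and the anomeric alkoxyl radical undergoes β-scission of the ring C–C bond, turning the ring carbon into the acetate carbonyl on the C2 oxygen and freeing C5 as a primary radical. This nucleophilic radical adds to the unsubstituted terminus of enone 9 (C6), and the electrophilic α-keto radical so formed is reduced by a second Fe(II) and protonated by methanol. The closest known reaction types are the Fe(II)-promoted fragmentation of ozonolysis-derived α-alkoxy hydroperoxides to esters plus alkyl radicals (dealkenylative functionalisation, and the Fe/Cu fragmentation of cyclic α-alkoxy hydroperoxides to alkenyl esters) and the Fe(II)-terminated redox addition of peroxide-derived alkyl radicals to electron-poor alkenes; merging them on a cyclic peroxyketal with an enone trap is the new part. No new stereocentre is kept: the peroxyketal carbon of 10 is destroyed again, and the C2–O bond is never broken, so the (R) centre derived from 2 is carried through. The selectivities needed are ring C–C over C–CH3 scission (primary versus methyl radical), addition over radical dimerisation or hydrogen abstraction (excess 9, low radical concentration), and reduction of the adduct radical only (Fe(II) reduces α-carbonyl radicals but not unactivated alkyl radicals).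

**Step 5**
Reactants: 11 (2R)-1-[3,5-bis(benzyloxy)phenyl]-8-oxotridecan-2-yl acetate
Product: 12 (2R)-1-(3,5-dihydroxyphenyl)-8-oxotridecan-2-yl acetate
Conditions: H2 (1 atm), 10% Pd/C, EtOAc, rt
Reagents that add atoms: none
Why: Catalytic hydrogenolysis of aryl benzyl ethers; the aliphatic ketone and the non-benzylic secondary acetate should be inert under these conditions.

**Compound list**
1 | 1,3-bis(benzyloxy)-5-bromobenzene | Brc1cc(OCc2ccccc2)cc(OCc2ccccc2)c1 | starting material
2 | (S)-epichlorohydrin, (2S)-2-(chloromethyl)oxirane | ClC[C@@H]1CO1 | starting material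
3 | [3,5-bis(benzyloxy)phenyl]magnesium bromide | Br[Mg]c1cc(OCc2ccccc2)cc(OCc2ccccc2)c1 | intermediate
4 | (2S)-1-[3,5-bis(benzyloxy)phenyl]-3-chloropropan-2-ol | ClC[C@H](Cc1cc(OCc2ccccc2)cc(OCc2ccccc2)c1)O | intermediate
5 | (2S)-2-[3,5-bis(benzyloxy)benzyl]oxirane | C1[C@H](Cc2cc(OCc3ccccc3)cc(OCc3ccccc3)c2)O1 | intermediate
6 | 4-bromo-2-methylbut-1-ene | C=C(C)CCBr | starting material
7 | (3-methylbut-3-en-1-yl)magnesium bromide | C=C(C)CC[Mg]Br | intermediate
8 | (2R)-1-[3,5-bis(benzyloxy)phenyl]-6-methylhept-6-en-2-ol | C=C(C)CCC[C@H](Cc1cc(OCc2ccccc2)cc(OCc2ccccc2)c1)O | intermediate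
9 | oct-1-en-3-one | C=CC(=O)CCCCC | starting material
10 | (6R)-6-[3,5-bis(benzyloxy)benzyl]-2-hydroperoxy-2-methyltetrahydro-2H-pyran (both C2 epimers) | CC1(OO)CCC[C@H](Cc2cc(OCc3ccccc3)cc(OCc3ccccc3)c2)O1 | intermediate
11 | (2R)-1-[3,5-bis(benzyloxy)phenyl]-8-oxotridecan-2-yl acetate | CCCCCC(=O)CCCCC[C@H](Cc1cc(OCc2ccccc2)cc(OCc2ccccc2)c1)OC(C)=O | intermediate
12 | (2R)-1-(3,5-dihydroxyphenyl)-8-oxotridecan-2-yl acetate | CCCCCC(=O)CCCCC[C@H](Cc1cc(O)cc(O)c1)OC(C)=O | target

**Total step count:** 5. **Longest linear sequence:** 5 steps (1 → 4 → 5 → 8 → 11 → 12).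

**Steps most likely to fail**

Step 4 (proposed new method). The Criegee intermediate may close to a secondary ozonide with formaldehyde instead of being captured by the hydroxyl, ozone may attack the electron-rich arene, and the C5 radical may dimerise, abstract hydrogen or start oligomerisation of the enone before it is trapped 1:1 and reduced. The fallback uses known chemistry, sets out from 5 and returns at 11, forming the same C5–C6 bond. Copper-catalysed opening of 5 with vinylmagnesium bromide would give (2R)-1-[3,5-bis(benzyloxy)phenyl]pent-4-en-2-ol F1. Acetylation (Ac2O, pyridine, DMAP) would give (2R)-1-[3,5-bis(benzyloxy)phenyl]pent-4-en-2-yl acetate F2. Hydroboration with 9-BBN and oxidation with NaBO3 would give (2R)-1-[3,5-bis(benzyloxy)phenyl]-5-hydroxypentan-2-yl acetate F3. Appel iodination (I2, PPh3, imidazole) would give (2R)-1-[3,5-bis(benzyloxy)phenyl]-5-iodopentan-2-yl acetate F4. A tin-free Giese addition of F4 to 9 ((Me3Si)3SiH, AIBN, toluene, 80 °C) would then give 11.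

Step 1. Enantiopurity may be eroded when halide opens the epoxide of 2 and the halohydrin recloses in the opposite sense, and the Grignard reagent may attack the C–Cl carbon. The fallback sets out from 1 (through 3) and returns at 5. Coupling of 3 with allyl bromide would give 1-allyl-3,5-bis(benzyloxy)benzene F5, and mCPBA epoxidation would give racemic 2-[3,5-bis(benzyloxy)benzyl]oxirane F6. Hydrolytic kinetic resolution with (S,S)-(salen)Co(III)OAc and 0.55 equiv of water, the catalyst enantiomer expected to hydrate the (R)-epoxide, should leave 5 in high enantiomeric purity.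

Step 3. Magnesium halide may open or rearrange the benzyl-substituted epoxide before the slower sp3–sp3 coupling takes place. The fallback reverses the order of the two epoxide openings, sets out from 6 (through 7) and returns at 8. Reagent 7 would open (R)-epichlorohydrin F7, the purchased enantiomer of 2, under CuI catalysis to give (2R)-1-chloro-6-methylhept-6-en-2-ol F8. NaOH would close it to (2R)-2-(4-methylpent-4-en-1-yl)oxirane F9. The aryl Grignard reagent 3 with catalytic CuI would then open this simple alkyl oxirane at CH2 to give 8.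

**Further compounds**
F1 | step 4 | (2R)-1-[3,5-bis(benzyloxy)phenyl]pent-4-en-2-ol | C=CC[C@H](Cc1cc(OCc2ccccc2)cc(OCc2ccccc2)c1)O
F2 | step 4 | (2R)-1-[3,5-bis(benzyloxy)phenyl]pent-4-en-2-yl acetate | C=CC[C@H](Cc1cc(OCc2ccccc2)cc(OCc2ccccc2)c1)OC(C)=O
F3 | step 4 | (2R)-1-[3,5-bis(benzyloxy)phenyl]-5-hydroxypentan-2-yl acetate | OCCC[C@H](Cc1cc(OCc2ccccc2)cc(OCc2ccccc2)c1)OC(C)=O
F4 | step 4 | (2R)-1-[3,5-bis(benzyloxy)phenyl]-5-iodopentan-2-yl acetate | ICCC[C@H](Cc1cc(OCc2ccccc2)cc(OCc2ccccc2)c1)OC(C)=O
F5 | step 1 | 1-allyl-3,5-bis(benzyloxy)benzene | C=CCc1cc(OCc2ccccc2)cc(OCc2ccccc2)c1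
F6 | step 1 | racemic 2-[3,5-bis(benzyloxy)benzyl]oxirane | C1C(Cc2cc(OCc3ccccc3)cc(OCc3ccccc3)c2)O1
F7 | step 3 | (R)-epichlorohydrin (purchased enantiomer of 2) | ClC[C@H]1CO1
F8 | step 3 | (2R)-1-chloro-6-methylhept-6-en-2-ol | C=C(C)CCC[C@H](CCl)O
F9 | step 3 | (2R)-2-(4-methylpent-4-en-1-yl)oxirane | C=C(C)CCC[C@@H]1CO1
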